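**Retrosynthetic overview**

1. The last C–C bond joins the ester-bearing butenolide carbon to the benzylic CH2 by asymmetric phase-transfer benzylation of the C–H butenolide with a 6-(bromomethyl)chroman; one global O-debenzylation follows.
2. The strategy rests on the dihydropyran ring of the chroman: carbinol C3 lies between the gem-dimethyl carbon C2 and the benzylic C4H2, so it is the C4-deoxygenated form of the 3,4-epoxide of a 2,2-dimethyl-2H-chromene. Catalytic asymmetric epoxidation of C3=C4 sets C3, and benzylic hydrogenolysis then removes the C4–O bond.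
3. The chromene comes from methyl 4-hydroxybenzoate by propargylation and aryl propargyl ether Claisen rearrangement with oxa-6π closure; its C6 ester later becomes the CH2Br handle.
4. The butenolide comes from 3,4-bis(benzyloxy)benzaldehyde through the arylpyruvate (azlactone route), aldol–lactonization with methyl glyoxylate and enol O-methylation.
5. Ring order: pyran ring (step 2), oxirane fused to it (step 3, opened in step 4), butenolide ring (step 11).

Key step: step 3

Remark: the SMILES is read as (S) at the ester-bearing butenolide carbon and (R) at the chroman carbinol; the butenolide is discussed as a furan-2(5H)-one (C3 OMe, C4 aryl, C5 ester-bearing), whereas the systematic names count the ester-bearing carbon as C2 of a 2,5-dihydrofuran-2-carboxylate.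

**Route**

Step 1
Reactants: 1 methyl 4-hydroxybenzoate; 2 3-chloro-3-methylbut-1-yne
Product: 3 methyl 4-[(2-methylbut-3-yn-2-yl)oxy]benzoate
Conditions: K2CO3, KI (cat.), acetone, reflux
Reagents that add atoms: none
Why: Williamson-type O-alkylation of the phenoxide by the tertiary propargylic chloride, a standard entry to 1,1-dimethylpropargyl aryl ethers, helped by the acidity of the para-ester phenol.

Step 2
Reactants: 3 methyl 4-[(2-methylbut-3-yn-2-yl)oxy]benzoate
Product: 7 methyl 2,2-dimethyl-2H-chromene-6-carboxylate, via allenyl dienone 4 (not isolated), via allenylphenol 5 (not isolated), via ortho-quinone methide 6 (not isolated)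
Conditions: PhNEt2, 190 °C
Reagents that add atoms: none
Why: Aryl propargyl ether Claisen rearrangement ([3,3]) followed by tautomerization, 1,5-hydrogen shift and oxa-6π electrocyclization should close the pyran ring, and the two equivalent ortho positions allow only one chromene.

Step 3
Reactants: 7 methyl 2,2-dimethyl-2H-chromene-6-carboxylate
Product: 8 methyl (3R,4R)-3,4-epoxy-2,2-dimethylchroman-6-carboxylate
Conditions: (R,R)-N,N'-bis(3,5-di-tert-butylsalicylidene)-1,2-cyclohexanediaminomanganese chloride (4 mol %), 4-phenylpyridine N-oxide (20 mol %), aq NaOCl (Na2HPO4 buffer, pH 11.3), CH2Cl2, 0 °C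
Reagents that add atoms: sodium hypochlorite, [Na+].[O-]Cl
Why: Hypochlorite oxidizes the trivalent manganese salen complex to a pentavalent oxo-manganese species, which transfers its oxygen to the C3=C4 alkene by side-on approach, the first C–O bond forming at C3 to leave a benzylic radical at C4 that collapses to the second C–O bond. This is the Jacobsen–Katsuki epoxidation, for which 2,2-dimethylchromenes are a standard substrate class. The oxirane is closed by this formal [2+1] oxygen-atom transfer (3-exo collapse of the C4 radical onto the manganese-bound oxygen), and since the alkene is held cis in the pyran ring only the cis-fused epoxide can form. Both new stereocenters, C3 and C4, are set together by the twofold-symmetric (R,R)-ligand, whose tert-butyl groups and cyclohexanediamine backbone leave one trajectory open and so expose one enantioface, which should give the (3R,4R)-epoxide. The selectivity needed is enantiofacial only: there is a single alkene, the fused arene and the gem-dimethyl group at C2 differentiate its two ends for the catalyst, and the C6 ester lowers the electron density of the arene so that ring oxidation and opening of the epoxide should not compete in the buffered two-phase medium.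

Step 4
Reactants: 8 methyl (3R,4R)-3,4-epoxy-2,2-dimethylchroman-6-carboxylate
Product: 9 methyl (3R)-3-hydroxy-2,2-dimethylchroman-6-carboxylate
Conditions: H2 (1 atm), 10% Pd/C, EtOAc, rt
Reagents that add atoms: none
Why: Catalytic hydrogenolysis cleaves only the benzylic C4–O bond of the aryl epoxide, so the oxygen stays on C3 with its configuration untouched and the carbinol is (R).

Step 5
Reactants: 9 methyl (3R)-3-hydroxy-2,2-dimethylchroman-6-carboxylate
Product: 10 methyl (3R)-3-(benzyloxy)-2,2-dimethylchroman-6-carboxylate
Conditions: NaH, BnBr, Bu4NI (cat.), THF/DMF, 0 °C to rt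
Reagents that add atoms: benzyl bromide, BrCc1ccccc1
Why: Williamson benzylation of the hindered secondary alkoxide with iodide catalysis; the aryl ester has no enolizable position and C3 cannot epimerize.

Step 6
Reactants: 10 methyl (3R)-3-(benzyloxy)-2,2-dimethylchroman-6-carboxylate
Product: 11 [(3R)-3-(benzyloxy)-2,2-dimethylchroman-6-yl]methanol
Conditions: LiAlH4, THF, 0 °C; then H2O, aq NaOH
Reagents that add atoms: none
Why: Hydride reduction of the aryl ester to the benzylic alcohol, which leaves the benzyl ether and the chroman untouched.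

Step 7
Reactants: 11 [(3R)-3-(benzyloxy)-2,2-dimethylchroman-6-yl]methanol
Product: 12 (3R)-3-(benzyloxy)-6-(bromomethyl)-2,2-dimethylchroman
Conditions: CBr4, PPh3, CH2Cl2, 0 °C; filtered through a short silica pad and used at once
Reagents that add atoms: carbon tetrabromide, BrC(Br)(Br)Br
Why: Appel bromination under neutral conditions converts the primary benzylic alcohol without touching the benzyl ether; the para-alkoxybenzyl bromide is labile and is therefore not stored.

Step 8
Reactants: 13 3,4-bis(benzyloxy)benzaldehyde; 14 N-acetylglycine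
Product: 16 (4Z)-4-[3,4-bis(benzyloxy)benzylidene]-2-methyl-1,3-oxazol-5(4H)-one, via 2-methyloxazol-5(4H)-one 15 (not isolated)
Conditions: NaOAc, Ac2O, 110 °C
Reagents that add atoms: none
Why: Erlenmeyer azlactone synthesis, in which cyclodehydration of the acylglycine gives the oxazolone whose acidic CH2 condenses with the aldehyde in a Perkin-type manner.

Step 9
Reactants: 16 (4Z)-4-[3,4-bis(benzyloxy)benzylidene]-2-methyl-1,3-oxazol-5(4H)-one
Product: 18 3-[3,4-bis(benzyloxy)phenyl]-2-oxopropanoic acid, via acetamidocinnamic acid 17 (not isolated)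
Conditions: acetone/H2O, reflux; then 1 M HCl/1,4-dioxane, 90 °C
Reagents that add atoms: water, O
Why: Classical azlactone hydrolysis: ring opening to the acetamidocinnamic acid and acid hydrolysis of the enamide give the arylpyruvic acid, and aryl benzyl ethers tolerate dilute aqueous HCl.

Step 10
Reactants: 18 3-[3,4-bis(benzyloxy)phenyl]-2-oxopropanoic acid
Product: 19 methyl 3-[3,4-bis(benzyloxy)phenyl]-2-oxopropanoate
Conditions: KHCO3, MeI, DMF, rt
Reagents that add atoms: iodomethane, CI
Why: Carboxylate alkylation with a base too weak to deprotonate the enol, so only the acid is methylated.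

Step 11
Reactants: 19 methyl 3-[3,4-bis(benzyloxy)phenyl]-2-oxopropanoate; 20 methyl glyoxylate
Product: 22 racemic methyl 3-[3,4-bis(benzyloxy)phenyl]-4-hydroxy-5-oxo-2,5-dihydrofuran-2-carboxylate, via aldol adduct 21 (not isolated)
Conditions: Et3N, 20 (excess, freshly distilled), CH2Cl2, 0 °C to rt; then 1 M HCl
Reagents that add atoms: none
Why: Aldol addition of the arylpyruvate enolate to the very electrophilic glyoxylate aldehyde, then 5-exo-trig lactonization onto the activated keto ester and enolization (the classical isotetronic acid synthesis); the ring CH is formed racemic, which is irrelevant because it is deprotonated in step 13.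

Step 12
Reactants: 22 racemic methyl 3-[3,4-bis(benzyloxy)phenyl]-4-hydroxy-5-oxo-2,5-dihydrofuran-2-carboxylate
Product: 23 racemic methyl 3-[3,4-bis(benzyloxy)phenyl]-4-methoxy-5-oxo-2,5-dihydrofuran-2-carboxylate
Conditions: TMSCHN2, MeOH/toluene, 0 °C to rt
Reagents that add atoms: trimethylsilyldiazomethane, C[Si](C)(C)C=[N+]=[N-]
Why: Base-free O-methylation of the acidic enol by the diazoalkane, which avoids deprotonation and C-methylation at the ester-bearing ring carbon.

Step 13
Reactants: 23 racemic methyl 3-[3,4-bis(benzyloxy)phenyl]-4-methoxy-5-oxo-2,5-dihydrofuran-2-carboxylate; 12 (3R)-3-(benzyloxy)-6-(bromomethyl)-2,2-dimethylchroman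
Product: 24 methyl (2S)-2-{[(3R)-3-(benzyloxy)-2,2-dimethylchroman-6-yl]methyl}-3-[3,4-bis(benzyloxy)phenyl]-4-methoxy-5-oxo-2,5-dihydrofuran-2-carboxylate
Conditions: O-allyl-N-(9-anthracenylmethyl)cinchonidinium bromide (10 mol %), Cs2CO3 (solid), toluene (degassed), −20 °C, argon
Reagents that add atoms: none
Why: Proposed new method: solid Cs2CO3 removes the ring C–H of 23 (alpha to the ester, vinylogous to the lactone carbonyl), the resulting 2-oxidofuran pairs with the chiral ammonium cation in toluene, and SN2 attack of the ester-bearing carbon on bromide 12 from the open face of the ion pair should form the quaternary centre, intended as (S); attack there is expected over the methoxy-bearing carbon because it restores the conjugated butenolide and is less hindered, the closest known reaction types being the cinchona-ammonium-catalysed asymmetric benzylation of cyclic alpha-acyloxy esters such as phthalide-3-carboxylates and of alpha-substituted beta-keto esters and malonates, and since the sense of induction cannot be predicted it is assigned on the first run, the pseudoenantiomeric cinchoninium salt being used if the (R)-epimer prevails and any minor epimer being a separable diastereomer of 24.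

Step 14
Reactants: 24 methyl (2S)-2-{[(3R)-3-(benzyloxy)-2,2-dimethylchroman-6-yl]methyl}-3-[3,4-bis(benzyloxy)phenyl]-4-methoxy-5-oxo-2,5-dihydrofuran-2-carboxylate
Product: 25 methyl (2S)-3-(3,4-dihydroxyphenyl)-2-{[(3R)-3-hydroxy-2,2-dimethylchroman-6-yl]methyl}-4-methoxy-5-oxo-2,5-dihydrofuran-2-carboxylate
Conditions: H2 (1 atm), 10% Pd/C, EtOAc/MeOH, rt; work-up under argon
Reagents that add atoms: none
Why: Hydrogenolysis of the two aryl benzyl ethers and the alkyl benzyl ether in one operation, the tetrasubstituted aryl- and methoxy-substituted butenolide alkene being too hindered to be reduced at 1 atm.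

**Compound list**

1 | methyl 4-hydroxybenzoate | COC(=O)c1ccc(O)cc1 | starting material
2 | 3-chloro-3-methylbut-1-yne | CC(C)(Cl)C#C | starting material
3 | methyl 4-[(2-methylbut-3-yn-2-yl)oxy]benzoate | COC(=O)c1ccc(OC(C)(C)C#C)cc1 | intermediate
4 | allenyl dienone, methyl 3-(3-methylbuta-1,2-dien-1-yl)-4-oxocyclohexa-1,5-diene-1-carboxylate (not isolated) | COC(=O)C1=CC(C=C=C(C)C)C(=O)C=C1 | intermediate
5 | allenylphenol, methyl 4-hydroxy-3-(3-methylbuta-1,2-dien-1-yl)benzoate (not isolated) | COC(=O)c1ccc(O)c(C=C=C(C)C)c1 | intermediate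
6 | ortho-quinone methide, methyl (3Z)-3-(3-methylbut-2-en-1-ylidene)-4-oxocyclohexa-1,5-diene-1-carboxylate (not isolated) | COC(=O)C1=C/C(=C/C=C(C)C)C(=O)C=C1 | intermediate
7 | methyl 2,2-dimethyl-2H-chromene-6-carboxylate | COC(=O)c1ccc2c(c1)C=CC(C)(C)O2 | intermediate
8 | methyl (3R,4R)-3,4-epoxy-2,2-dimethylchroman-6-carboxylate | COC(=O)c1ccc2c(c1)[C@@H]3[C@@H](O3)C(C)(C)O2 | intermediate
9 | methyl (3R)-3-hydroxy-2,2-dimethylchroman-6-carboxylate | COC(=O)c1ccc2c(c1)C[C@@H](O)C(C)(C)O2 | intermediate
10 | methyl (3R)-3-(benzyloxy)-2,2-dimethylchroman-6-carboxylate | COC(=O)c1ccc2c(c1)C[C@@H](OCc1ccccc1)C(C)(C)O2 | intermediate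
11 | [(3R)-3-(benzyloxy)-2,2-dimethylchroman-6-yl]methanol | OCc1ccc2c(c1)C[C@@H](OCc1ccccc1)C(C)(C)O2 | intermediate
12 | (3R)-3-(benzyloxy)-6-(bromomethyl)-2,2-dimethylchroman | BrCc1ccc2c(c1)C[C@@H](OCc1ccccc1)C(C)(C)O2 | intermediate
13 | 3,4-bis(benzyloxy)benzaldehyde | O=Cc1ccc(OCc2ccccc2)c(OCc2ccccc2)c1 | starting material
14 | N-acetylglycine | CC(=O)NCC(=O)O | starting material
15 | 2-methyloxazol-5(4H)-one (not isolated) | CC1=NCC(=O)O1 | intermediate
16 | (4Z)-4-[3,4-bis(benzyloxy)benzylidene]-2-methyl-1,3-oxazol-5(4H)-one | CC1=N/C(=C\c2ccc(OCc3ccccc3)c(OCc3ccccc3)c2)C(=O)O1 | intermediate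
17 | (2Z)-2-acetamido-3-[3,4-bis(benzyloxy)phenyl]prop-2-enoic acid (not isolated) | CC(=O)N/C(=C\c1ccc(OCc2ccccc2)c(OCc2ccccc2)c1)C(=O)O | intermediate
18 | 3-[3,4-bis(benzyloxy)phenyl]-2-oxopropanoic acid | OC(=O)C(=O)Cc1ccc(OCc2ccccc2)c(OCc2ccccc2)c1 | intermediate
19 | methyl 3-[3,4-bis(benzyloxy)phenyl]-2-oxopropanoate | COC(=O)C(=O)Cc1ccc(OCc2ccccc2)c(OCc2ccccc2)c1 | intermediate
20 | methyl glyoxylate | COC(=O)C=O | starting material
21 | aldol adduct, dimethyl 3-[3,4-bis(benzyloxy)phenyl]-2-hydroxy-4-oxopentanedioate (diastereomer mixture, not isolated) | COC(=O)C(O)C(c1ccc(OCc2ccccc2)c(OCc2ccccc2)c1)C(=O)C(=O)OC | intermediate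
22 | racemic methyl 3-[3,4-bis(benzyloxy)phenyl]-4-hydroxy-5-oxo-2,5-dihydrofuran-2-carboxylate | COC(=O)C1OC(=O)C(O)=C1c1ccc(OCc2ccccc2)c(OCc2ccccc2)c1 | intermediate
23 | racemic methyl 3-[3,4-bis(benzyloxy)phenyl]-4-methoxy-5-oxo-2,5-dihydrofuran-2-carboxylate | COC(=O)C1OC(=O)C(OC)=C1c1ccc(OCc2ccccc2)c(OCc2ccccc2)c1 | intermediate
24 | methyl (2S)-2-{[(3R)-3-(benzyloxy)-2,2-dimethylchroman-6-yl]methyl}-3-[3,4-bis(benzyloxy)phenyl]-4-methoxy-5-oxo-2,5-dihydrofuran-2-carboxylate | COC(=O)[C@@]1(Cc2ccc3c(c2)C[C@@H](OCc2ccccc2)C(C)(C)O3)OC(=O)C(OC)=C1c1ccc(OCc2ccccc2)c(OCc2ccccc2)c1 | intermediate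
25 | methyl (2S)-3-(3,4-dihydroxyphenyl)-2-{[(3R)-3-hydroxy-2,2-dimethylchroman-6-yl]methyl}-4-methoxy-5-oxo-2,5-dihydrofuran-2-carboxylate | COC(=O)[C@@]1(Cc2ccc3c(c2)C[C@@H](O)C(C)(C)O3)OC(=O)C(OC)=C1c1ccc(O)c(O)c1 | target

**Step count**

Total steps: 14. Longest linear sequence: 9 steps (steps 1–7, 13, 14); the butenolide branch (steps 8–12) is 5 steps.

**Steps most likely to fail**

1. Step 13 (proposed new method). The ion pair may discriminate the two faces poorly. Alkylation may also take place at the methoxy-bearing ring carbon or at oxygen, and the electron-rich dienolate may be degraded by traces of oxygen. Fallback by known chemistry, without catalyst control: setting out from 23, O-silylation (TBSOTf, Et3N, CH2Cl2, 0 °C) would give the 2-silyloxyfuran methyl 3-[3,4-bis(benzyloxy)phenyl]-5-(tert-butyldimethylsilyloxy)-4-methoxyfuran-2-carboxylate F1. Silver-assisted ionization of bromide 12 in its presence (AgOCOCF3, CH2Cl2, −78 °C) is a vinylogous Mukaiyama-type SN1 alkylation of a silyloxyfuran at the ring carbon remote from the silyloxy group. It should give 24 together with its epimer at the quaternary carbon, methyl (2R)-2-{[(3R)-3-(benzyloxy)-2,2-dimethylchroman-6-yl]methyl}-3-[3,4-bis(benzyloxy)phenyl]-4-methoxy-5-oxo-2,5-dihydrofuran-2-carboxylate F2. The two are diastereomers and would be separated by preparative HPLC, so the route is rejoined at 24 at the cost of half the material.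

2. Step 11. Self-condensation of the arylpyruvate and base-induced oligomerization of the glyoxylate may outrun the crossed aldol addition. Fallback: setting out from 19, silylation (TMSCl, Et3N, CH2Cl2) would give the enol silane methyl (2Z)-3-[3,4-bis(benzyloxy)phenyl]-2-(trimethylsilyloxy)prop-2-enoate F3. A Lewis-acid-catalysed Mukaiyama aldol addition to 20 (Sc(OTf)3 cat., CH2Cl2, −78 °C) with acidic work-up (1 M HCl, THF) then leads through 21 to the lactone, and the route is rejoined at 22. No free enolate and no base are present in this variant.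

3. Step 4. On palladium the epoxide may isomerize to the chroman-3-one or be opened by adventitious acid instead of undergoing clean C4–O hydrogenolysis. Fallback: setting out from 8, opening with bromide at the benzylic carbon with inversion (LiBr, AcOH, THF, rt) would give the trans-bromohydrin methyl (3S,4S)-4-bromo-3-hydroxy-2,2-dimethylchroman-6-carboxylate F4. Radical reduction of the C–Br bond (Bu3SnH, AIBN, toluene, 80 °C) then removes the halogen without touching the carbinol carbon, and the route is rejoined at 9.

**Further compounds**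

F1 | step 13 | methyl 3-[3,4-bis(benzyloxy)phenyl]-5-(tert-butyldimethylsilyloxy)-4-methoxyfuran-2-carboxylate | COC(=O)C1=C(c2ccc(OCc3ccccc3)c(OCc3ccccc3)c2)C(OC)=C(O[Si](C)(C)C(C)(C)C)O1
F2 | step 13 | methyl (2R)-2-{[(3R)-3-(benzyloxy)-2,2-dimethylchroman-6-yl]methyl}-3-[3,4-bis(benzyloxy)phenyl]-4-methoxy-5-oxo-2,5-dihydrofuran-2-carboxylate | COC(=O)[C@]1(Cc2ccc3c(c2)C[C@@H](OCc2ccccc2)C(C)(C)O3)OC(=O)C(OC)=C1c1ccc(OCc2ccccc2)c(OCc2ccccc2)c1
F3 | step 11 | methyl (2Z)-3-[3,4-bis(benzyloxy)phenyl]-2-(trimethylsilyloxy)prop-2-enoate | COC(=O)/C(O[Si](C)(C)C)=C/c1ccc(OCc2ccccc2)c(OCc2ccccc2)c1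
F4 | step 4 | methyl (3S,4S)-4-bromo-3-hydroxy-2,2-dimethylchroman-6-carboxylate | COC(=O)c1ccc2c(c1)[C@H](Br)[C@@H](O)C(C)(C)O2
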